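**Retrosynthetic overview**

1. The target is the 9-O-(E)-caffeate of (−)-lariciresinol, (2R,3S,4S), with the 2-aryl trans to the 3-CH2O group and the 3-CH2O cis to the 4-benzyl. The last bonds formed are four ArO–H (fluoride desilylation) and the ester C–O (Steglich), from bis-O-TIPS (−)-lariciresinol and bis-O-TBS caffeic acid.
2. The oxolane ring (second and last ring made) comes from acid-mediated benzylic cycloetherification of a triol, which arises by LiAlH4 opening of an α-(hydroxybenzyl)-β-benzyl-γ-butyrolactone.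
3. The key C–C bond (C2–C3 of the oxolane) comes from an intermolecular aldol of the lithium enolate of an (S)-β-(arylmethyl)-γ-butyrolactone with O-TIPS-vanillin, trans to the β-substituent.
4. The butyrolactone ring (first ring made, later opened) comes from Evans alkylation of an N-(3-arylpropanoyl)-(R)-4-benzyl-oxazolidinone with tert-butyl bromoacetate, LiBH4 removal of the auxiliary and lactonisation.
5. Starting materials: ferulic acid, vanillin, caffeic acid, (R)-4-benzyl-1,3-oxazolidin-2-one, tert-butyl bromoacetate.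

Assumption: NaN(SiMe3)2 and LiN(i-Pr)2 are bought as stock solutions, and 16 and 17 are carried as mixtures of carbinol epimers because step 10 erases that centre.

**Route**

Step 1
Reactants: 1 ferulic acid, (E)-3-(4-hydroxy-3-methoxyphenyl)prop-2-enoic acid
Product: 2 dihydroferulic acid, 3-(4-hydroxy-3-methoxyphenyl)propanoic acid
Conditions: H2 (1 atm), 10% Pd/C, MeOH, rt
Reagents that add atoms: none
Why: Heterogeneous catalytic hydrogenation saturates only the cinnamic C=C; arene, acid and aryl ether are inert and no stereocentre is involved.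

Step 2
Reactants: 2 dihydroferulic acid
Product: 4 3-[3-methoxy-4-(triisopropylsilyloxy)phenyl]propanoic acid, via TIPS ester 3 (not isolated)
Conditions: TIPSCl (2.3 equiv), imidazole, DMF, rt; then K2CO3, MeOH/THF/H2O, rt, 1 h; 1 M HCl to pH 3
Reagents that add atoms: triisopropylsilyl chloride, CC(C)[Si](Cl)(C(C)C)C(C)C
Why: Exhaustive silylation followed by selective saponification of the far more labile silyl ester leaves the hindered aryl TIPS ether, which tolerates the bases, hydrides and acids used later.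

Step 3
Reactants: 4 3-[3-methoxy-4-(triisopropylsilyloxy)phenyl]propanoic acid; 5 (R)-4-benzyl-1,3-oxazolidin-2-one
Product: 7 (4R)-4-benzyl-3-{3-[3-methoxy-4-(triisopropylsilyloxy)phenyl]propanoyl}-1,3-oxazolidin-2-one, via mixed pivalic anhydride 6 (not isolated)
Conditions: pivaloyl chloride, Et3N, THF, −20 °C, 1 h; then LiCl, 5, −20 °C → rt
Reagents that add atoms: none
Why: N-acylation of the oxazolidinone through the mixed pivalic anhydride (LiCl/Et3N variant) needs no strong base and leaves the aryl silyl ether untouched.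

Step 4
Reactants: 7 (4R)-4-benzyl-3-{3-[3-methoxy-4-(triisopropylsilyloxy)phenyl]propanoyl}-1,3-oxazolidin-2-one; 8 tert-butyl bromoacetate
Product: 10 tert-butyl (3S)-4-[(4R)-4-benzyl-2-oxo-1,3-oxazolidin-3-yl]-3-[3-methoxy-4-(triisopropylsilyloxy)benzyl]-4-oxobutanoate, via sodium Z-enolate 9 (not isolated)
Conditions: NaN(SiMe3)2 (1.1 equiv, 1 M in THF), THF, −78 °C, 45 min; then 8 (2 equiv), −78 → −40 °C
Reagents that add atoms: none
Why: Evans asymmetric alkylation, in which the chelated Z-enolate is attacked by the reactive α-bromo ester on the face opposite the C4 benzyl of the (R)-auxiliary, setting the new centre as S (dr typically >95:5, minor isomer removed by chromatography).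

Step 5
Reactants: 10 tert-butyl (3S)-4-[(4R)-4-benzyl-2-oxo-1,3-oxazolidin-3-yl]-3-[3-methoxy-4-(triisopropylsilyloxy)benzyl]-4-oxobutanoate
Product: 11 tert-butyl (3S)-4-hydroxy-3-[3-methoxy-4-(triisopropylsilyloxy)benzyl]butanoate
Conditions: LiBH4 (1.5 equiv), H2O (1.5 equiv), Et2O, 0 °C
Reagents that add atoms: none
Why: Chemoselective reductive cleavage of the imide by LiBH4 gives the primary alcohol and returns the auxiliary, while the tert-butyl ester is not reduced and the stereocentre is not epimerised.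

Step 6
Reactants: 11 tert-butyl (3S)-4-hydroxy-3-[3-methoxy-4-(triisopropylsilyloxy)benzyl]butanoate
Product: 12 (4S)-4-[3-methoxy-4-(triisopropylsilyloxy)benzyl]dihydrofuran-2(3H)-one
Conditions: CF3CO2H (10 equiv), CH2Cl2, 0 °C → rt
Reagents that add atoms: none
Why: Acidolysis of the tert-butyl ester and spontaneous 5-exo acid-catalysed lactonisation of the γ-hydroxy acid close the butyrolactone without touching the stereocentre or the aryl TIPS ether.

Step 7
Reactants: 13 vanillin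
Product: 14 3-methoxy-4-(triisopropylsilyloxy)benzaldehyde
Conditions: TIPSCl (1.2 equiv), imidazole, DMF, rt
Reagents that add atoms: triisopropylsilyl chloride, CC(C)[Si](Cl)(C(C)C)C(C)C
Why: Standard imidazole-promoted silylation of a phenol; the aldehyde is unaffected.

Step 8
Reactants: 12 (4S)-4-[3-methoxy-4-(triisopropylsilyloxy)benzyl]dihydrofuran-2(3H)-one; 14 3-methoxy-4-(triisopropylsilyloxy)benzaldehyde
Product: 16 (3R,4S)-3-{hydroxy[3-methoxy-4-(triisopropylsilyloxy)phenyl]methyl}-4-[3-methoxy-4-(triisopropylsilyloxy)benzyl]dihydrofuran-2(3H)-one (both carbinol epimers), via lithium enolate 15 (not isolated)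
Conditions: LiN(i-Pr)2 (1.15 equiv, stock solution), THF, −78 °C, 1 h; then 14 (1.2 equiv), −78 °C, 1 h; AcOH quench at −78 °C
Reagents that add atoms: none
Why: Intermolecular aldol addition of the lactone enolate to a non-enolisable aldehyde, which approaches anti to the C4 benzyl group so that C3 is set trans (3R); the carbinol centre forms as a mixture that step 10 erases.

Step 9
Reactants: 16 (3R,4S)-3-{hydroxy[3-methoxy-4-(triisopropylsilyloxy)phenyl]methyl}-4-[3-methoxy-4-(triisopropylsilyloxy)benzyl]dihydrofuran-2(3H)-one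
Product: 17 (2S,3S)-2-{hydroxy[3-methoxy-4-(triisopropylsilyloxy)phenyl]methyl}-3-[3-methoxy-4-(triisopropylsilyloxy)benzyl]butane-1,4-diol (both carbinol epimers)
Conditions: LiAlH4 (2.5 equiv), THF, 0 °C, 1 h; H2O quench
Reagents that add atoms: none
Why: Hydride reduction of the lactone to the 1,4-diol touches no stereocentre, and aryl TIPS ethers tolerate LiAlH4 at 0 °C.

Step 10
Reactants: 17 (2S,3S)-2-{hydroxy[3-methoxy-4-(triisopropylsilyloxy)phenyl]methyl}-3-[3-methoxy-4-(triisopropylsilyloxy)benzyl]butane-1,4-diol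
Product: 18 {(2R,3S,4S)-2-[3-methoxy-4-(triisopropylsilyloxy)phenyl]-4-[3-methoxy-4-(triisopropylsilyloxy)benzyl]tetrahydrofuran-3-yl}methanol
Conditions: (±)-camphor-10-sulfonic acid (0.1 equiv), CH2Cl2, 0 °C → rt, monitored by TLC; Et3N quench
Reagents that add atoms: none
Why: Acid-catalysed SN1 cycloetherification, in which the p-silyloxybenzylic cation is captured 5-exo by the primary hydroxyl on the benzyl-bearing carbon; both carbinol epimers converge on 2R because the aryl group settles trans to the adjacent CH2OH (the all-cis alternative is strongly disfavoured and the closure is reversible).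

Step 11
Reactants: 19 caffeic acid
Product: 21 (E)-3-[3,4-bis(tert-butyldimethylsilyloxy)phenyl]prop-2-enoic acid, via tris-TBS ester 20 (not isolated)
Conditions: TBSCl (3.5 equiv), imidazole, DMF, rt; then AcOH/THF/H2O (3:1:1), rt
Reagents that add atoms: tert-butyldimethylsilyl chloride, CC(C)(C)[Si](C)(C)Cl
Why: Exhaustive silylation followed by mild hydrolysis of the labile silyl ester gives the catechol-protected acid with the E-alkene untouched.

Step 12
Reactants: 18 {(2R,3S,4S)-2-[3-methoxy-4-(triisopropylsilyloxy)phenyl]-4-[3-methoxy-4-(triisopropylsilyloxy)benzyl]tetrahydrofuran-3-yl}methanol; 21 (E)-3-[3,4-bis(tert-butyldimethylsilyloxy)phenyl]prop-2-enoic acid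
Product: 22 {(2R,3S,4S)-2-[3-methoxy-4-(triisopropylsilyloxy)phenyl]-4-[3-methoxy-4-(triisopropylsilyloxy)benzyl]tetrahydrofuran-3-yl}methyl (E)-3-[3,4-bis(tert-butyldimethylsilyloxy)phenyl]prop-2-enoate
Conditions: EDC·HCl (1.5 equiv), DMAP (0.3 equiv), CH2Cl2, 0 °C → rt
Reagents that add atoms: none
Why: Steglich esterification acylates the only free hydroxyl, a primary alcohol, under neutral conditions that leave the benzylic ether, the silyl ethers and all stereocentres intact.

Step 13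
Reactants: 22 {(2R,3S,4S)-2-[3-methoxy-4-(triisopropylsilyloxy)phenyl]-4-[3-methoxy-4-(triisopropylsilyloxy)benzyl]tetrahydrofuran-3-yl}methyl (E)-3-[3,4-bis(tert-butyldimethylsilyloxy)phenyl]prop-2-enoate
Product: 23 [(2R,3S,4S)-2-(4-hydroxy-3-methoxyphenyl)-4-(4-hydroxy-3-methoxybenzyl)tetrahydrofuran-3-yl]methyl (E)-3-(3,4-dihydroxyphenyl)prop-2-enoate (CNP0132883.1)
Conditions: Bu4NF (5 equiv), AcOH (5 equiv), THF, 0 °C → rt, under argon
Reagents that add atoms: none
Why: Fluoride-mediated desilylation removes all four aryl silyl ethers, and the AcOH buffer keeps phenoxide basicity low so the cinnamate ester, the E-alkene and the benzylic ether survive.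

**Compound list**

1 | ferulic acid, (E)-3-(4-hydroxy-3-methoxyphenyl)prop-2-enoic acid | COc1cc(/C=C/C(=O)O)ccc1O | starting material
2 | dihydroferulic acid, 3-(4-hydroxy-3-methoxyphenyl)propanoic acid | COc1cc(CCC(=O)O)ccc1O | intermediate
3 | triisopropylsilyl 3-[3-methoxy-4-(triisopropylsilyloxy)phenyl]propanoate | COc1cc(CCC(=O)O[Si](C(C)C)(C(C)C)C(C)C)ccc1O[Si](C(C)C)(C(C)C)C(C)C | intermediate
4 | 3-[3-methoxy-4-(triisopropylsilyloxy)phenyl]propanoic acid | COc1cc(CCC(=O)O)ccc1O[Si](C(C)C)(C(C)C)C(C)C | intermediate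
5 | (R)-4-benzyl-1,3-oxazolidin-2-one | O=C1N[C@H](Cc2ccccc2)CO1 | starting material
6 | 3-[3-methoxy-4-(triisopropylsilyloxy)phenyl]propanoic pivalic anhydride | COc1cc(CCC(=O)OC(=O)C(C)(C)C)ccc1O[Si](C(C)C)(C(C)C)C(C)C | intermediate
7 | (4R)-4-benzyl-3-{3-[3-methoxy-4-(triisopropylsilyloxy)phenyl]propanoyl}-1,3-oxazolidin-2-one | COc1cc(CCC(=O)N2C(=O)OC[C@H]2Cc2ccccc2)ccc1O[Si](C(C)C)(C(C)C)C(C)C | intermediate
8 | tert-butyl bromoacetate | CC(C)(C)OC(=O)CBr | starting material
9 | sodium (Z)-enolate of 7 | [Na+].COc1cc(C/C=C(\[O-])N2C(=O)OC[C@H]2Cc2ccccc2)ccc1O[Si](C(C)C)(C(C)C)C(C)C | intermediate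
10 | tert-butyl (3S)-4-[(4R)-4-benzyl-2-oxo-1,3-oxazolidin-3-yl]-3-[3-methoxy-4-(triisopropylsilyloxy)benzyl]-4-oxobutanoate | COc1cc(C[C@@H](CC(=O)OC(C)(C)C)C(=O)N2C(=O)OC[C@H]2Cc2ccccc2)ccc1O[Si](C(C)C)(C(C)C)C(C)C | intermediate
11 | tert-butyl (3S)-4-hydroxy-3-[3-methoxy-4-(triisopropylsilyloxy)benzyl]butanoate | COc1cc(C[C@@H](CC(=O)OC(C)(C)C)CO)ccc1O[Si](C(C)C)(C(C)C)C(C)C | intermediate
12 | (4S)-4-[3-methoxy-4-(triisopropylsilyloxy)benzyl]dihydrofuran-2(3H)-one | COc1cc(C[C@@H]2COC(=O)C2)ccc1O[Si](C(C)C)(C(C)C)C(C)C | intermediate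
13 | vanillin | COc1cc(C=O)ccc1O | starting material
14 | 3-methoxy-4-(triisopropylsilyloxy)benzaldehyde | COc1cc(C=O)ccc1O[Si](C(C)C)(C(C)C)C(C)C | intermediate
15 | lithium enolate of 12 | [Li+].COc1cc(C[C@@H]2COC([O-])=C2)ccc1O[Si](C(C)C)(C(C)C)C(C)C | intermediate
16 | (3R,4S)-3-{hydroxy[3-methoxy-4-(triisopropylsilyloxy)phenyl]methyl}-4-[3-methoxy-4-(triisopropylsilyloxy)benzyl]dihydrofuran-2(3H)-one, both carbinol epimers | COc1cc(C[C@@H]2COC(=O)[C@H]2C(O)c2ccc(O[Si](C(C)C)(C(C)C)C(C)C)c(OC)c2)ccc1O[Si](C(C)C)(C(C)C)C(C)C | intermediate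
17 | (2S,3S)-2-{hydroxy[3-methoxy-4-(triisopropylsilyloxy)phenyl]methyl}-3-[3-methoxy-4-(triisopropylsilyloxy)benzyl]butane-1,4-diol, both carbinol epimers | COc1cc(C[C@H](CO)[C@@H](CO)C(O)c2ccc(O[Si](C(C)C)(C(C)C)C(C)C)c(OC)c2)ccc1O[Si](C(C)C)(C(C)C)C(C)C | intermediate
18 | {(2R,3S,4S)-2-[3-methoxy-4-(triisopropylsilyloxy)phenyl]-4-[3-methoxy-4-(triisopropylsilyloxy)benzyl]tetrahydrofuran-3-yl}methanol, bis-O-TIPS (−)-lariciresinol | COc1cc(C[C@@H]2CO[C@@H](c3ccc(O[Si](C(C)C)(C(C)C)C(C)C)c(OC)c3)[C@@H]2CO)ccc1O[Si](C(C)C)(C(C)C)C(C)C | intermediate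
19 | caffeic acid, (E)-3-(3,4-dihydroxyphenyl)prop-2-enoic acid | O=C(O)/C=C/c1ccc(O)c(O)c1 | starting material
20 | tert-butyldimethylsilyl (E)-3-[3,4-bis(tert-butyldimethylsilyloxy)phenyl]prop-2-enoate | CC(C)(C)[Si](C)(C)OC(=O)/C=C/c1ccc(O[Si](C)(C)C(C)(C)C)c(O[Si](C)(C)C(C)(C)C)c1 | intermediate
21 | (E)-3-[3,4-bis(tert-butyldimethylsilyloxy)phenyl]prop-2-enoic acid | O=C(O)/C=C/c1ccc(O[Si](C)(C)C(C)(C)C)c(O[Si](C)(C)C(C)(C)C)c1 | intermediate
22 | {(2R,3S,4S)-2-[3-methoxy-4-(triisopropylsilyloxy)phenyl]-4-[3-methoxy-4-(triisopropylsilyloxy)benzyl]tetrahydrofuran-3-yl}methyl (E)-3-[3,4-bis(tert-butyldimethylsilyloxy)phenyl]prop-2-enoate | COc1cc(C[C@@H]2CO[C@@H](c3ccc(O[Si](C(C)C)(C(C)C)C(C)C)c(OC)c3)[C@@H]2COC(=O)/C=C/c2ccc(O[Si](C)(C)C(C)(C)C)c(O[Si](C)(C)C(C)(C)C)c2)ccc1O[Si](C(C)C)(C(C)C)C(C)C | intermediate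
23 | [(2R,3S,4S)-2-(4-hydroxy-3-methoxyphenyl)-4-(4-hydroxy-3-methoxybenzyl)tetrahydrofuran-3-yl]methyl (E)-3-(3,4-dihydroxyphenyl)prop-2-enoate | COc1cc(C[C@@H]2CO[C@@H](c3ccc(O)c(OC)c3)[C@@H]2COC(=O)/C=C/c2ccc(O)c(O)c2)ccc1O | target

**Summary**

Total step count: 13. Longest linear sequence: 11 steps (steps 1–6, 8, 9, 10, 12, 13, from ferulic acid).

**Steps most likely to fail and fallbacks**

Step 8 (aldol). The lithium aldolate can revert or give a poor trans:cis ratio at C3. The fallback sets out from 12 and 14 and comes back at 16. Aldehyde 14 is oxidised (NaClO2, NaH2PO4, 2-methyl-2-butene, t-BuOH/H2O) to 3-methoxy-4-(triisopropylsilyloxy)benzoic acid F1. This is activated with 1,1'-carbonyldiimidazole in THF to (1H-imidazol-1-yl)[3-methoxy-4-(triisopropylsilyloxy)phenyl]methanone F2. A crossed Claisen condensation of the enolate of 12 (LiN(SiMe3)2, 2.2 equiv, THF, −78 °C) with F2 gives (3R,4S)-3-[3-methoxy-4-(triisopropylsilyloxy)benzoyl]-4-[3-methoxy-4-(triisopropylsilyloxy)benzyl]dihydrofuran-2(3H)-one F3, trans by thermodynamic control because C3 is epimerisable. NaBH4 in MeOH/THF at −20 °C reduces the ketone to 16, and either carbinol epimer serves.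

Step 9 (LiAlH4 reduction). The alkoxide of the β-hydroxy lactone can undergo retro-aldol cleavage before the lactone is reduced. The fallback sets out from 16 and comes back at 18. The carbinol is capped (Et3SiOSO2CF3, 2,6-lutidine, CH2Cl2, −78 °C) to give (3R,4S)-3-{[3-methoxy-4-(triisopropylsilyloxy)phenyl](triethylsilyloxy)methyl}-4-[3-methoxy-4-(triisopropylsilyloxy)benzyl]dihydrofuran-2(3H)-one F4, which cannot fragment. LiBH4 in THF at rt opens the lactone to (2S,3S)-2-{[3-methoxy-4-(triisopropylsilyloxy)phenyl](triethylsilyloxy)methyl}-3-[3-methoxy-4-(triisopropylsilyloxy)benzyl]butane-1,4-diol F5. Camphor-10-sulfonic acid in CH2Cl2 then ionises the benzylic silyl ether and closes the oxolane directly to 18, bypassing 17.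

Step 10 (cycloetherification). Ether formation is reversible under acid, so the benzylic cation can drift into irreversible Friedel–Crafts closure onto the other arene (aryltetralin), or ionisation of the silyl-protected carbinol can be sluggish. The fallback sets out from 17 and comes back at 23. Bu4NF/AcOH in THF removes both TIPS groups to give (2S,3S)-2-[hydroxy(4-hydroxy-3-methoxyphenyl)methyl]-3-(4-hydroxy-3-methoxybenzyl)butane-1,4-diol F6. With the free para-phenol the carbinol ionises through a p-quinone methide under very mild acid (pyridinium p-toluenesulfonate, MeCN, rt) and closes to (−)-lariciresinol F7. A chemoselective Mitsunobu esterification (PPh3, diisopropyl azodicarboxylate, THF, 0 °C) of its only aliphatic hydroxyl by acid 21 gives [(2R,3S,4S)-2-(4-hydroxy-3-methoxyphenyl)-4-(4-hydroxy-3-methoxybenzyl)tetrahydrofuran-3-yl]methyl (E)-3-[3,4-bis(tert-butyldimethylsilyloxy)phenyl]prop-2-enoate F8; the phenols are not competent nucleophiles beside the carboxylic acid. Bu4NF/AcOH then gives 23.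

**Further compounds**

F1 | step 8 | 3-methoxy-4-(triisopropylsilyloxy)benzoic acid | COc1cc(C(=O)O)ccc1O[Si](C(C)C)(C(C)C)C(C)C
F2 | step 8 | (1H-imidazol-1-yl)[3-methoxy-4-(triisopropylsilyloxy)phenyl]methanone | COc1cc(C(=O)n2ccnc2)ccc1O[Si](C(C)C)(C(C)C)C(C)C
F3 | step 8 | (3R,4S)-3-[3-methoxy-4-(triisopropylsilyloxy)benzoyl]-4-[3-methoxy-4-(triisopropylsilyloxy)benzyl]dihydrofuran-2(3H)-one | COc1cc(C[C@@H]2COC(=O)[C@H]2C(=O)c2ccc(O[Si](C(C)C)(C(C)C)C(C)C)c(OC)c2)ccc1O[Si](C(C)C)(C(C)C)C(C)C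
F4 | step 9 | (3R,4S)-3-{[3-methoxy-4-(triisopropylsilyloxy)phenyl](triethylsilyloxy)methyl}-4-[3-methoxy-4-(triisopropylsilyloxy)benzyl]dihydrofuran-2(3H)-one, both carbinol epimers | COc1cc(C[C@@H]2COC(=O)[C@H]2C(O[Si](CC)(CC)CC)c2ccc(O[Si](C(C)C)(C(C)C)C(C)C)c(OC)c2)ccc1O[Si](C(C)C)(C(C)C)C(C)C
F5 | step 9 | (2S,3S)-2-{[3-methoxy-4-(triisopropylsilyloxy)phenyl](triethylsilyloxy)methyl}-3-[3-methoxy-4-(triisopropylsilyloxy)benzyl]butane-1,4-diol, both carbinol epimers | COc1cc(C[C@H](CO)[C@@H](CO)C(O[Si](CC)(CC)CC)c2ccc(O[Si](C(C)C)(C(C)C)C(C)C)c(OC)c2)ccc1O[Si](C(C)C)(C(C)C)C(C)C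
F6 | step 10 | (2S,3S)-2-[hydroxy(4-hydroxy-3-methoxyphenyl)methyl]-3-(4-hydroxy-3-methoxybenzyl)butane-1,4-diol, both carbinol epimers | COc1cc(C[C@H](CO)[C@@H](CO)C(O)c2ccc(O)c(OC)c2)ccc1O
F7 | step 10 | (−)-lariciresinol, 4-[(2R,3S,4S)-4-(4-hydroxy-3-methoxybenzyl)-3-(hydroxymethyl)tetrahydrofuran-2-yl]-2-methoxyphenol | COc1cc(C[C@@H]2CO[C@@H](c3ccc(O)c(OC)c3)[C@@H]2CO)ccc1O
F8 | step 10 | [(2R,3S,4S)-2-(4-hydroxy-3-methoxyphenyl)-4-(4-hydroxy-3-methoxybenzyl)tetrahydrofuran-3-yl]methyl (E)-3-[3,4-bis(tert-butyldimethylsilyloxy)phenyl]prop-2-enoate | COc1cc(C[C@@H]2CO[C@@H](c3ccc(O)c(OC)c3)[C@@H]2COC(=O)/C=C/c2ccc(O[Si](C)(C)C(C)(C)C)c(O[Si](C)(C)C(C)(C)C)c2)ccc1O
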